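I decide to feed the partner and to keep the substrate in the flask from the start; here is the reckoning behind that choice.

| flask | substrate | partner | remark | time |
|---|---|---|---|---|
| larch | 0.20 M | 1.3 equiv | run made earlier |  |
| cedar | 0.28 M | 1.3 equiv | run made earlier |  |
| ash | 0.44 M | 1.3 equiv | run made earlier |  |
| alder | 0.20 M | 2 equiv | run made earlier |  |
| eta | 0.20 M | 1.30 equiv (fed, over 10 min) | all else is in the flask from the start; the feed brings no volume worth counting | 15 min |
| alpha | 0.20 M (fed, over 10 min) | 1.30 equiv | all else is in the flask from the start; the feed brings no volume worth counting | 15 min |
| gamma | 0.20 M | 1.30 equiv | everything together at the start | 15 min |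

- larch (time / min: target / %, substrate / %): 1.33: 9, 66; 4.00: 28, 39; 8.00: 38, 25; 10.0: 38, 29; 15.0: 39, 20
- cedar (time / min: target / %, substrate / %): 0.833: 3, 74; 2.50: 18, 47; 4.00: 30, 37; 6.00: 31, 28; 10.0: 40, 25
- ash (time / min: target / %, substrate / %): 0.667: 4, 76; 1.33: 13, 63; 2.50: 21, 42; 5.00: 34, 31; 10.0: 37, 23
- alder (time / min: target / %, substrate / %): 0.833: 5, 75; 2.50: 21, 49; 4.00: 30, 36; 6.00: 36, 29; 10.0: 42, 21

(readings scatter by 2 percentage points)

- the analysis behind the earlier runs scatters by 2 percentage points, standard deviation

1. the best flask by amount of target, in percent of the substrate charged; "all alike" if 1.5 percentage points covers them all (eta / alpha / gamma / all alike)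
2. amount of target at the end, in percent of the substrate charged, eta
3. amount of target at the end, in percent of the substrate charged, alpha
4. amount of target at the end, in percent of the substrate charged, gamma

Larch reads 39% target at 15.0 min on 1.3 equiv of partner, so I read its partner yield as 30.0%. By partner yield I mean percent target per equivalent of partner charged: the selectivity of the partner for target, if one partner makes one target.

The readings at 10.0 min show how it moves. Larch gives 29.2%, while alder, with 2 equiv, gives 21.0%, which is less partner yield for more partner. I call the ratio of the two, a reading with its scatter, the step g.

g = 1.39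

The first setting is the partner feed. In eta the partner enters over 10 min, so I expect a move in the direction from alder to larch, and I put the yield through the step once more:

eta: 30.0% × 1.39 = 41.7%, so target 54.3%

The second setting is the substrate feed. In alpha the whole partner charge meets a first trickle of substrate, so I take the step backwards:

alpha: 30.0% / 1.39 = 21.6%, so target 28.0%

Gamma repeats larch, so I expect 39%, and my figure for eta stands above it.

The forecast names gamma as best: eta 37% (26% to 42%), alpha 12% (8% to 18%), gamma 40% (37% to 43%). Its grounds for eta: “zero-order partner suggests little change”. My reckoning differs from it on the best flask.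

The flasks give eta 56.6%, alpha 22.9% and gamma 42.6%, so the best is eta.

    substrate ⇌ open intermediate (K = 1.60, k = 0.00660 /s)
    2 second intermediate → homo product (k = 0.0170 /M/s)
    partner → second intermediate (k = 0.100 /s)
    open intermediate + second intermediate → target (k = 0.0300 /M/s)
    partner → decomposed reagent (k = 0.00150 /s)

The partner yield is 43.5% in eta, 32.8% in gamma and 17.6% in alpha. The forecast and the flask part furthest on eta, by 20 percentage points of target against 11 points on alpha and 2.6 points on gamma. The neighbour is alpha left until 40 min. At 15.0 min alpha has partner at 0% and c(second intermediate) at 0.00961 M, which is 3.70% of the partner charged. Added to alpha's yield, that gives a ceiling of 21.3%. The neighbour reaches 21.0%, below that ceiling, with target at 27.4%.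

The earlier runs and the new flask are simulated for an exercise, and the scatter is random.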